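**Retrosynthetic overview**
- The depside ester C(=O)–OAr is disconnected last: an A-ring acid (phenols as benzyl ethers, ketone masked as a 1,3-dithiane) plus a B-ring phenol (benzyl ester, free ketone); dithiane hydrolysis and one hydrogenolysis finish the synthesis.
- Each 2-(2-oxoheptyl)benzoic acid comes from a 3-pentylisocoumarin, an enol lactone that is a latent keto acid and is opened with hydroxide.
- Key disconnection, used once per ring: the Ar(C6)–CH2 bond. A carboxylate-directed aryl–rhodium carbon (nucleophile) is joined to the α-carbon of 2-heptanone delivered as an α-oxo carbene from a sulfoxonium ylide (an enolonium-type electrophile), so two normally nucleophilic carbons are coupled.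
- The ylide comes from hexanoyl chloride and dimethylsulfoxonium methylide.
- Ring order: both benzene rings are bought; the A-series pyranone ring is formed and opened, then the A-series dithiane is formed; the B-series pyranone ring is formed and opened; the dithiane is removed after esterification.

Assumption: the target has no stereocentre and is achiral, so no stereocontrol is needed; 2,4-bis(benzyloxy)benzoic acid and 4-hydroxy-2-methoxybenzoic acid are taken as catalogue compounds.

**Route**

Step 1
Reactants: 1 trimethylsulfoxonium iodide; 2 hexanoyl chloride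
Product: 4 1-[dimethyl(oxo)-λ6-sulfanylidene]heptan-2-one, via dimethylsulfoxonium methylide 3 (not isolated)
Conditions: 1 (3 equiv), KOtBu (3 equiv), THF, reflux, 2 h; then 2 (1 equiv), 0 °C → rt
Reagents that add atoms: none
Why: Acylation of a sulfur ylide (Corey–Chaykovsky reagent chemistry): methylide 3 adds to the acid chloride and a second equivalent of 3 removes the now acidic α-proton, giving the bench-stable carbonyl-stabilised ylide.

Step 2
Reactants: 5 2,4-bis(benzyloxy)benzoic acid; 4 1-[dimethyl(oxo)-λ6-sulfanylidene]heptan-2-one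
Product: 7 6,8-bis(benzyloxy)-3-pentyl-1H-isochromen-1-one, via keto acid 6 (not isolated)
Conditions: [Cp*RhCl2]2 (4 mol %), AgSbF6 (16 mol %), NaOAc (0.5 equiv), 4 (1.5 equiv), CF3CH2OH, 80 °C
Reagents that add atoms: none
Why: Carboxylate-directed Cp*Rh(III) C–H activation/annulation with a sulfoxonium ylide (a known isocoumarin synthesis): the arene is rhodated at C6, the only free ortho C–H, the ylide loses DMSO to form an α-oxo rhodium carbene whose carbon (the α-carbon of the future ketone, here an enolonium-type electrophile) takes up the nucleophilic aryl group by migratory insertion, and protodemetalation to keto acid 6 is followed by cyclodehydration to the enol lactone under the hot, acidic conditions.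

Step 3
Reactants: 7 6,8-bis(benzyloxy)-3-pentyl-1H-isochromen-1-one
Product: 6 2,4-bis(benzyloxy)-6-(2-oxoheptyl)benzoic acid
Conditions: KOH (5 equiv), EtOH/H2O 4:1, 80 °C; then 1 M HCl, 0 °C, to pH 3
Reagents that add atoms: water, O (delivered as aqueous KOH)
Why: Saponification of an enol lactone: hydroxide adds at C1 and the ring opens to a carboxylate plus an enolate that is protonated to the ketone, the carboxylate cannot undergo Dieckmann-type closure, the benzyl ethers are inert, and cold acidification frees the keto acid without re-lactonisation.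

Step 4
Reactants: 6 2,4-bis(benzyloxy)-6-(2-oxoheptyl)benzoic acid
Product: 8 2,4-bis(benzyloxy)-6-[(2-pentyl-1,3-dithian-2-yl)methyl]benzoic acid
Conditions: HS(CH2)3SH (1.5 equiv), BF3·OEt2 (0.5 equiv), CH2Cl2, 0 °C → rt
Reagents that add atoms: 1,3-propanedithiol, SCCCS
Why: Lewis acid-catalysed dithioketalisation: at 0 °C thiol capture of the activated ketone is faster than cyclodehydration back to 7 and the dithiane is the thermodynamic sink, so the enolisable carbonyl that would lactonise onto an activated carboxyl in step 8 is masked while the acid stays free.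

Step 5
Reactants: 9 4-hydroxy-2-methoxybenzoic acid; 4 1-[dimethyl(oxo)-λ6-sulfanylidene]heptan-2-one
Product: 11 6-hydroxy-8-methoxy-3-pentyl-1H-isochromen-1-one, via keto acid 10 (not isolated)
Conditions: [Cp*RhCl2]2 (4 mol %), AgSbF6 (16 mol %), NaOAc (0.5 equiv), 4 (1.5 equiv), CF3CH2OH, 80 °C
Reagents that add atoms: none
Why: The same carboxylate-directed Rh(III) C–H activation/annulation as in step 2: C6 is again the only free ortho C–H, and the phenol, para to the directing carboxylate and unable to chelate, is expected to be tolerated by the cationic Cp*Rh(III) catalyst, which does not promote O–H insertion of the ylide.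

Step 6
Reactants: 11 6-hydroxy-8-methoxy-3-pentyl-1H-isochromen-1-one
Product: 10 4-hydroxy-2-methoxy-6-(2-oxoheptyl)benzoic acid
Conditions: KOH (5 equiv), EtOH/H2O 4:1, 80 °C; then 1 M HCl, 0 °C, to pH 3
Reagents that add atoms: water, O (delivered as aqueous KOH)
Why: Saponification of the enol lactone as in step 3, with the phenol carried through as its phenoxide and returned on cold acidification together with the keto acid.

Step 7
Reactants: 10 4-hydroxy-2-methoxy-6-(2-oxoheptyl)benzoic acid
Product: 12 benzyl 4-hydroxy-2-methoxy-6-(2-oxoheptyl)benzoate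
Conditions: BnBr (1.05 equiv), KHCO3 (1.2 equiv), DMF, rt
Reagents that add atoms: benzyl bromide, BrCc1ccccc1
Why: SN2 O-alkylation of the carboxylate: bicarbonate deprotonates only the carboxylic acid, not the phenol or the ketone α-CH2, so the benzyl ester forms chemoselectively and no carboxyl activation (hence no enol lactonisation) is involved.

Step 8
Reactants: 8 2,4-bis(benzyloxy)-6-[(2-pentyl-1,3-dithian-2-yl)methyl]benzoic acid; 12 benzyl 4-hydroxy-2-methoxy-6-(2-oxoheptyl)benzoate
Product: 14 benzyl 4-({2,4-bis(benzyloxy)-6-[(2-pentyl-1,3-dithian-2-yl)methyl]benzoyl}oxy)-2-methoxy-6-(2-oxoheptyl)benzoate, via mixed trifluoroacetic anhydride 13 (not isolated)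
Conditions: (CF3CO)2O (2 equiv), toluene, 0 °C → rt
Reagents that add atoms: none
Why: Mixed-anhydride (trifluoroacetic anhydride) esterification, the classical depside coupling: the electron-rich, doubly ortho-substituted acid reacts through mixed anhydride 13 and its acylium-like ionisation, which is insensitive to steric hindrance, and the unhindered 4-OH of 12 is acylated while the dithiane keeps the A-ring ketone from enol-lactonising.

Step 9
Reactants: 14 benzyl 4-({2,4-bis(benzyloxy)-6-[(2-pentyl-1,3-dithian-2-yl)methyl]benzoyl}oxy)-2-methoxy-6-(2-oxoheptyl)benzoate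
Product: 15 benzyl 4-{[2,4-bis(benzyloxy)-6-(2-oxoheptyl)benzoyl]oxy}-2-methoxy-6-(2-oxoheptyl)benzoate
Conditions: MeI (15 equiv), CaCO3 (5 equiv), MeCN/H2O 9:1, 45 °C
Reagents that add atoms: water, O
Why: Alkylative dithiane hydrolysis: S-methylation turns sulfur into a leaving group, water adds to the thionium ion and the ketone is released under CaCO3-buffered, near-neutral conditions that leave the benzyl ethers, both esters and the base-sensitive aryl ester next to the new enolisable ketone intact.

Step 10
Reactants: 15 benzyl 4-{[2,4-bis(benzyloxy)-6-(2-oxoheptyl)benzoyl]oxy}-2-methoxy-6-(2-oxoheptyl)benzoate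
Product: 16 arthonioic acid
Conditions: H2 (1 atm), 10% Pd/C, EtOAc, rt
Reagents that add atoms: none
Why: Catalytic hydrogenolysis of the two benzyl ethers and the benzyl ester under neutral conditions, which avoids the base that would let the A-ring ketone enolate expel the phenoxide (isocoumarin formation) and leaves the non-conjugated ketones and the aryl ester untouched.

**Compound list**
1 | trimethylsulfoxonium iodide | C[S+](C)(C)=O.[I-] | starting material
2 | hexanoyl chloride | CCCCCC(Cl)=O | starting material
3 | dimethylsulfoxonium methylide | [CH2-][S+](C)(C)=O | intermediate (not isolated)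
4 | 1-[dimethyl(oxo)-λ6-sulfanylidene]heptan-2-one | CCCCCC(=O)[CH-][S+](C)(C)=O | intermediate
5 | 2,4-bis(benzyloxy)benzoic acid | OC(=O)c1ccc(OCc2ccccc2)cc1OCc1ccccc1 | starting material
6 | 2,4-bis(benzyloxy)-6-(2-oxoheptyl)benzoic acid | CCCCCC(=O)Cc1cc(OCc2ccccc2)cc(OCc2ccccc2)c1C(=O)O | intermediate (not isolated in step 2, isolated in step 3)
7 | 6,8-bis(benzyloxy)-3-pentyl-1H-isochromen-1-one | CCCCCC1=Cc2cc(OCc3ccccc3)cc(OCc3ccccc3)c2C(=O)O1 | intermediate
8 | 2,4-bis(benzyloxy)-6-[(2-pentyl-1,3-dithian-2-yl)methyl]benzoic acid | CCCCCC1(Cc2cc(OCc3ccccc3)cc(OCc3ccccc3)c2C(=O)O)SCCCS1 | intermediate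
9 | 4-hydroxy-2-methoxybenzoic acid | COc1cc(O)ccc1C(=O)O | starting material
10 | 4-hydroxy-2-methoxy-6-(2-oxoheptyl)benzoic acid | CCCCCC(=O)Cc1cc(O)cc(OC)c1C(=O)O | intermediate (not isolated in step 5, isolated in step 6)
11 | 6-hydroxy-8-methoxy-3-pentyl-1H-isochromen-1-one | CCCCCC1=Cc2cc(O)cc(OC)c2C(=O)O1 | intermediate
12 | benzyl 4-hydroxy-2-methoxy-6-(2-oxoheptyl)benzoate | CCCCCC(=O)Cc1cc(O)cc(OC)c1C(=O)OCc1ccccc1 | intermediate
13 | 2,4-bis(benzyloxy)-6-[(2-pentyl-1,3-dithian-2-yl)methyl]benzoic trifluoroacetic anhydride | CCCCCC1(Cc2cc(OCc3ccccc3)cc(OCc3ccccc3)c2C(=O)OC(=O)C(F)(F)F)SCCCS1 | intermediate (not isolated)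
14 | benzyl 4-({2,4-bis(benzyloxy)-6-[(2-pentyl-1,3-dithian-2-yl)methyl]benzoyl}oxy)-2-methoxy-6-(2-oxoheptyl)benzoate | CCCCCC(=O)Cc1cc(OC(=O)c2c(CC3(CCCCC)SCCCS3)cc(OCc3ccccc3)cc2OCc2ccccc2)cc(OC)c1C(=O)OCc1ccccc1 | intermediate
15 | benzyl 4-{[2,4-bis(benzyloxy)-6-(2-oxoheptyl)benzoyl]oxy}-2-methoxy-6-(2-oxoheptyl)benzoate | CCCCCC(=O)Cc1cc(OC(=O)c2c(CC(=O)CCCCC)cc(OCc3ccccc3)cc2OCc2ccccc2)cc(OC)c1C(=O)OCc1ccccc1 | intermediate
16 | arthonioic acid, 4-{[2,4-dihydroxy-6-(2-oxoheptyl)benzoyl]oxy}-2-methoxy-6-(2-oxoheptyl)benzoic acid | CCCCCC(=O)Cc1cc(O)cc(O)c1C(=O)Oc1cc(CC(=O)CCCCC)c(C(=O)O)c(OC)c1 | target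

**Summary**
Total step count: 10.
Longest linear sequence: 7 steps (1, 2, 3, 4, 8, 9, 10; the B-ring branch 1, 5, 6, 7, 8, 9, 10 is equally long).

The three steps most likely to fail are step 5, step 2 and step 8.

The annulation of step 5 is the most exposed, because the free phenol may be O-alkylated by the protonated ylide or may bind the catalyst. The fallback protects the phenol as an ester that falls off in the next operation anyway. It sets out from 9, which is acetylated (Ac2O, pyridine) to 4-acetoxy-2-methoxybenzoic acid F3. F3 is annulated with 4 under the conditions of step 5, passing through 4-acetoxy-2-methoxy-6-(2-oxoheptyl)benzoic acid F4, which is not isolated, to 8-methoxy-1-oxo-3-pentyl-1H-isochromen-6-yl acetate F5. Treating F5 with the aqueous KOH of step 6 cleaves acetate and lactone together, and the route is rejoined at 10.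

The annulation of step 2 can fail because the free acid protonates the ylide (leading to O-alkylation) or because the ortho-benzyloxy acid is rhodated sluggishly. The fallback changes the directing group to an N-methoxy amide, which binds rhodium more strongly and removes the free acid. It sets out from 5, which is coupled with methoxyamine hydrochloride (EDC, HOBt, iPr2NEt) to 2,4-bis(benzyloxy)-N-methoxybenzamide F1. Rh(III)-catalysed reaction of F1 with 4, with a zinc triflate additive that steers ring closure to oxygen, gives the ortho-alkylated 2,4-bis(benzyloxy)-N-methoxy-6-(2-oxoheptyl)benzamide F2, which is not isolated. F2 lactonises through its ketone oxygen with loss of methoxyamine, and the route is rejoined at 7.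

The esterification of step 8 can fail because the acid is doubly ortho-substituted and because a dithiane sulfur may intercept the acylium-like intermediate and fragment the thioketal. The fallback replaces the ionising mixed anhydride by an isolated, compact acyl donor that reacts by addition–elimination. It sets out from 8, which is converted with cyanuric fluoride and pyridine in CH2Cl2 into 2,4-bis(benzyloxy)-6-[(2-pentyl-1,3-dithian-2-yl)methyl]benzoyl fluoride F6. F6 acylates 12 in MeCN in the presence of K2CO3 and catalytic DMAP, and the route is rejoined at 14.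

**Further compounds**
F1 | step 2 | 2,4-bis(benzyloxy)-N-methoxybenzamide | CONC(=O)c1ccc(OCc2ccccc2)cc1OCc1ccccc1
F2 | step 2 | 2,4-bis(benzyloxy)-N-methoxy-6-(2-oxoheptyl)benzamide | CCCCCC(=O)Cc1cc(OCc2ccccc2)cc(OCc2ccccc2)c1C(=O)NOC
F3 | step 5 | 4-acetoxy-2-methoxybenzoic acid | COc1cc(OC(C)=O)ccc1C(=O)O
F4 | step 5 | 4-acetoxy-2-methoxy-6-(2-oxoheptyl)benzoic acid | CCCCCC(=O)Cc1cc(OC(C)=O)cc(OC)c1C(=O)O
F5 | step 5 | 8-methoxy-1-oxo-3-pentyl-1H-isochromen-6-yl acetate | CCCCCC1=Cc2cc(OC(C)=O)cc(OC)c2C(=O)O1
F6 | step 8 | 2,4-bis(benzyloxy)-6-[(2-pentyl-1,3-dithian-2-yl)methyl]benzoyl fluoride | CCCCCC1(Cc2cc(OCc3ccccc3)cc(OCc3ccccc3)c2C(F)=O)SCCCS1
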